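**Retrosynthetic overview**
- The strategy rests on C3 of ring A, the ring carbon that carries the 2-methylbutanoyl group and lies between the ring carbonyls C2 and C4. Replacing it by oxygen gives a spiro oxane-2,4,6-trione (a 3-oxoglutaric anhydride) that already holds the spiro carbon and the methyl/prenyl carbon. Ring A is therefore closed last, by double C-acylation of the methyl carbon of (R)-3-methylpentan-2-one.
- The anhydride comes from a di-tert-butyl 3-oxoglutarate, made by C-acylation of the C6 ester enolate of the cis-hydrindane with an enantiopure malonyl half-ester chloride. The spiro centre is set by equatorial attack; the methyl/prenyl centre comes from a phase-transfer alkylation.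
- The cis-hydrindane comes from (R)-3-(nitromethyl)cyclopentanone and tert-butyl 2-(bromomethyl)acrylate (nitronate allylation, then enamine Michael ring closure), followed by a Nef reaction and double methyl addition from the convex face.
- Ring order: cyclopentane (bought), cyclohexane (step 3), anhydride ring (step 13), ring A (step 15).

Key step: step 15

**Assumptions**
- The target is treated as the enol tautomer drawn in its SMILES; the ring A tautomers interconvert and are one compound.
- The sense of induction of the organocatalysts in steps 1 and 9 is assumed to give the configurations drawn; if it is opposite, the quinine-derived amine or the (S,S)-ammonium salt is used and nothing else changes.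

**Route**

Step 1
Reactants: 1 cyclopent-2-en-1-one; 2 nitromethane
Product: 3 (3R)-3-(nitromethyl)cyclopentan-1-one
Conditions: 2 (5 equiv), 9-amino-9-deoxy-epi-quinidine (10 mol %), PhCO2H (20 mol %), THF, rt
Reagents that add atoms: none
Why: Organocatalytic asymmetric Michael addition of a nitroalkane to a cyclic enone, in which the iminium ion of the enone is attacked on one face by the nitronate, setting the future ring-fusion carbon C3a as R; this centre is beta to the ketone and cannot epimerise.

Step 2
Reactants: 3 (3R)-3-(nitromethyl)cyclopentan-1-one; 4 tert-butyl 2-(bromomethyl)prop-2-enoate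
Product: 5 tert-butyl 2-methylidene-4-nitro-4-[(1R)-3-oxocyclopentyl]butanoate (epimers at the nitro carbon)
Conditions: K2CO3 (1.5 equiv), MeCN, 0 °C to rt; 3 in 1.3-fold excess, 4 added slowly
Reagents that add atoms: none
Why: The nitro-stabilised carbanion, by far the most acidic site, adds to the bromomethyl acrylate by conjugate addition and loss of bromide (SN2' allylation at carbon), and the excess of 3 limits double allylation; the new nitro-bearing centre is removed in step 4.

Step 3
Reactants: 5 tert-butyl 2-methylidene-4-nitro-4-[(1R)-3-oxocyclopentyl]butanoate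
Product: 6 tert-butyl (3aR,7aR)-4-nitro-1-oxooctahydro-1H-indene-6-carboxylate (cis-fused; epimers at C4 and C6)
Conditions: pyrrolidine (30 mol %), AcOH (30 mol %), MeCN, 40 °C; aqueous AcOH work-up
Reagents that add atoms: none
Why: Stork enamine Michael addition in the 6-endo-trig mode, as in the alpha,alpha'-annulation of ketone enamines with 2-(bromomethyl)acrylates: only the enamine towards C2 can reach the acrylate terminus through a six-membered transition state, and the tether on the neighbouring carbon forces the new bond onto the same face, so the ring fusion is cis (7aR).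

Step 4
Reactants: 6 tert-butyl (3aR,7aR)-4-nitro-1-oxooctahydro-1H-indene-6-carboxylate
Product: 8 tert-butyl (3aR,7aR)-1,4-dioxooctahydro-1H-indene-6-carboxylate (C6 epimers), via potassium nitronate 7 (not isolated)
Conditions: KOH (1.1 equiv), MeOH, 0 °C; then KHSO5 (as 2KHSO5·KHSO4·K2SO4), K2HPO4 buffer, H2O/MeOH, 0 °C to rt
Reagents that add atoms: potassium peroxymonosulfate, [K+].[O-]S(=O)(=O)OO
Why: Oxidative Nef reaction: the single equivalent of base is taken up by the nitro C–H, the nitronate carbon is oxidised by peroxymonosulfate and nitrite is lost, and the buffered medium leaves the now doubly enolisable cis-dione without time to epimerise.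

Step 5
Reactants: 8 tert-butyl (3aR,7aR)-1,4-dioxooctahydro-1H-indene-6-carboxylate
Product: 9 tert-butyl (1S,3aR,4S,7aR)-1,4-dihydroxy-1,4-dimethyloctahydro-1H-indene-6-carboxylate (C6 epimers)
Conditions: MeMgBr (4 equiv), CeCl3 (4 equiv, dried), THF, −78 to −40 °C; aq. NH4Cl
Reagents that add atoms: methylmagnesium bromide, C[Mg]Br
Why: Organocerium addition to both ketones, which suppresses enolisation and spares the tert-butyl ester; each carbonyl of the folded cis-hydrindane is attacked from its convex face, so both methyl groups end up cis to the ring-fusion hydrogens and both hydroxyl groups on the concave face (1S,4S).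

Step 6
Reactants: 9 tert-butyl (1S,3aR,4S,7aR)-1,4-dihydroxy-1,4-dimethyloctahydro-1H-indene-6-carboxylate
Product: 10 tert-butyl (1S,3aR,4S,7aR)-1,4-dimethyl-1,4-bis[(trimethylsilyl)oxy]octahydro-1H-indene-6-carboxylate (C6 epimers)
Conditions: 1-(trimethylsilyl)imidazole (4 equiv), CH2Cl2, rt
Reagents that add atoms: 1-(trimethylsilyl)imidazole, C[Si](C)(C)n1ccnc1
Why: Silylation of the two tertiary alcohols with a strong neutral silyl donor, which does not touch the tert-butyl ester.

Step 7
Reactants: 11 2,2,5-trimethyl-1,3-dioxane-4,6-dione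
Product: 12 3-tert-butoxy-2-methyl-3-oxopropanoic acid (racemic)
Conditions: tBuOH (5 equiv), toluene, reflux
Reagents that add atoms: tert-butanol, CC(C)(C)O
Why: Thermal alcoholysis of a 5-alkyl Meldrum's acid opens the dioxanedione to the malonic half ester with loss of acetone.

Step 8
Reactants: 12 3-tert-butoxy-2-methyl-3-oxopropanoic acid; 13 2,2-diphenylethan-1-ol
Product: 14 1-tert-butyl 3-(2,2-diphenylethyl) 2-methylpropanedioate (racemic)
Conditions: DCC (1.1 equiv), DMAP (5 mol %), CH2Cl2, 0 °C to rt
Reagents that add atoms: none
Why: Steglich esterification of the free carboxyl gives the mixed malonate whose two ester groups differ strongly in size and in lability to hydroxide.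

Step 9
Reactants: 14 1-tert-butyl 3-(2,2-diphenylethyl) 2-methylpropanedioate; 15 1-bromo-3-methylbut-2-ene (prenyl bromide)
Product: 16 1-tert-butyl 3-(2,2-diphenylethyl) (2R)-2-methyl-2-(3-methylbut-2-en-1-yl)propanedioate
Conditions: 15 (1.5 equiv), N-spiro binaphthyl ammonium salt (R,R)-3,4,5-trifluorophenyl-NAS bromide (5 mol %), 50% aq. KOH, toluene, −40 °C
Reagents that add atoms: none
Why: Asymmetric phase-transfer alkylation of an alpha-methylmalonate mixed ester: the chiral ammonium enolate ion pair exposes one face to the allylic bromide, which sets the methyl/prenyl quaternary centre as R.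

Step 10
Reactants: 16 1-tert-butyl 3-(2,2-diphenylethyl) (2R)-2-methyl-2-(3-methylbut-2-en-1-yl)propanedioate
Product: 17 (2R)-3-tert-butoxy-2-methyl-2-(3-methylbut-2-en-1-yl)-3-oxopropanoic acid
Conditions: 1 M aq. KOH, MeOH, rt; then 1 M HCl to pH 3 at 0 °C
Reagents that add atoms: potassium hydroxide, [K+].[OH-]
Why: Saponification cleaves the primary alkyl ester while the tert-butyl ester resists acyl attack by hydroxide, and the quaternary centre has no proton through which it could racemise.

Step 11
Reactants: 17 (2R)-3-tert-butoxy-2-methyl-2-(3-methylbut-2-en-1-yl)-3-oxopropanoic acid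
Product: 18 tert-butyl (2S)-2-(chlorocarbonyl)-2,5-dimethylhex-4-enoate
Conditions: 1-chloro-N,N,2-trimethylprop-1-en-1-amine (1.2 equiv), CH2Cl2, 0 °C to rt; used crude
Reagents that add atoms: 1-chloro-N,N,2-trimethylprop-1-en-1-amine, CC(C)=C(Cl)N(C)C
Why: The alpha-chloroenamine converts the acid into the acyl chloride under neutral conditions without HCl, so the tert-butyl ester and the trisubstituted alkene survive; the descriptor changes to S only because the CIP ranking of the two carbonyl groups changes.

Step 12
Reactants: 10 tert-butyl (1S,3aR,4S,7aR)-1,4-dimethyl-1,4-bis[(trimethylsilyl)oxy]octahydro-1H-indene-6-carboxylate; 18 tert-butyl (2S)-2-(chlorocarbonyl)-2,5-dimethylhex-4-enoate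
Product: 20 tert-butyl (1S,3aR,4S,6R,7aR)-6-[(2R)-2-(tert-butoxycarbonyl)-2,5-dimethylhex-4-enoyl]-1,4-dimethyl-1,4-bis[(trimethylsilyl)oxy]octahydro-1H-indene-6-carboxylate, via lithium enolate 19 (not isolated)
Conditions: LiN(iPr)2 (1.15 equiv), THF, −78 °C; then 18 (1.3 equiv), −78 to −20 °C; aq. NH4Cl
Reagents that add atoms: none
Why: Claisen-type C-acylation of an alpha,alpha-disubstituted ester lithium enolate by an acyl chloride, giving a product with no acidic proton; the cyclohexane sits in the chair with the C4 methyl axial on the alpha face (the other chair would place C1 and the C4 silyloxy group 1,3-diaxial), so the acyl chloride enters equatorially from the beta face and the new acyl group is cis to the silyloxy groups (6R), both C6 epimers of 10 converging on the one enolate.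

Step 13
Reactants: 20 tert-butyl (1S,3aR,4S,6R,7aR)-6-[(2R)-2-(tert-butoxycarbonyl)-2,5-dimethylhex-4-enoyl]-1,4-dimethyl-1,4-bis[(trimethylsilyl)oxy]octahydro-1H-indene-6-carboxylate
Product: 23 (1S,3aR,4S,5'R,6R,7aR)-1,4,5'-trimethyl-5'-(3-methylbut-2-en-1-yl)-1,4-bis[(trimethylsilyl)oxy]octahydrospiro[indene-6,3'-oxane]-2',4',6'-trione, via bis(trimethylsilyl) ester 21 (not isolated), via acyl chloride silyl ester 22 (not isolated)
Conditions: TMSOTf (3 equiv), 2,6-lutidine (4 equiv), CH2Cl2, 0 °C to rt; volatiles removed; then (COCl)2 (1.1 equiv), DMF (cat.), CH2Cl2, 0 °C; filtered under argon, used crude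
Reagents that add atoms: none
Why: Buffered silyl triflate exchanges both tert-butyl esters for trimethylsilyl esters with loss of isobutene, oxalyl chloride/DMF turns one silyl ester into the acyl chloride, and the neighbouring silyl ester closes the six-membered anhydride with loss of Me3SiCl; no free beta-keto acid is formed, so decarboxylation is avoided, and the ketone between the two quaternary carbons cannot enolise.

Step 14
Reactants: 24 (2R)-2-methylbutanoic acid
Product: 25 (3R)-3-methylpentan-2-one
Conditions: MeLi (2.2 equiv), Et2O, 0 °C; poured into cold 1 M HCl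
Reagents that add atoms: methyllithium, [Li]C
Why: Addition of methyllithium to the lithium carboxylate gives a stable geminal dialkoxide that collapses to the methyl ketone only on hydrolysis, and the alpha-hydrogen of the carboxylate is not removed under these conditions, so the stereocentre is kept.

Step 15
Reactants: 23 spiro anhydride (bis-trimethylsilyl ether); 25 (3R)-3-methylpentan-2-one
Product: 29 target bis(trimethylsilyl) ether, via lithium enolate 26 (not isolated), via dilithium keto carboxylate 27 (not isolated), via keto acid 28 (not isolated)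
Conditions: 25 (2.2 equiv), LiN(iPr)2 (2.1 equiv), THF, −78 °C; 23 in THF, −78 °C; HCl in Et2O (4.2 equiv), −78 °C; DMAP (3 equiv), DCC (1.5 equiv), −78 °C to rt; aq. citric acid work-up
Reagents that add atoms: none
Why: Proposed new method: LiN(iPr)2 at −78 °C removes a methyl proton of 25 irreversibly, enolate 26 adds to one anhydride carbonyl of 23 and the ring opens to the diketonate carboxylate 27 (a second equivalent of 26 acts as base); after protonation to 28, DCC/DMAP converts the freed carboxyl into an acylpyridinium ion that is attacked by the central carbon of the 1,3-diketone, so this one carbon becomes bonded to both former anhydride carbonyls. The closest known reactions are the AlCl3-mediated double C-acylation of enol acetates by succinic or glutaric anhydride to 2-acylcycloalkane-1,3-diones, the opening of cyclic anhydrides by ketone lithium enolates, and the carbodiimide/DMAP C-acylation of 1,3-diketones by carboxylic acids; their combination on a fully substituted 3-oxoglutaric anhydride is new. Ring A closes in the 6-(enolendo)-exo-trig mode. No stereocentre is formed: the ring and quaternary centres cannot epimerise, and the side-chain methine is protected by kinetic deprotonation at the methyl group and, after the first acylation, by the far more acidic diketone CH2. The step needs attack at an anhydride carbonyl rather than at the ketone between the two quaternary carbons (secured by the neopentyl shielding on both sides of that ketone), it does not matter which anhydride carbonyl reacts first (both end on the same carbon), and C- over O-acylation in the closure is secured because DMAP returns any enol lactone to the acylpyridinium ion and the triketone enolate is the thermodynamic sink.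

Step 16
Reactants: 29 target bis(trimethylsilyl) ether
Product: 30 CNP0236509.3
Conditions: HF·pyridine, pyridine, THF, 0 °C
Reagents that add atoms: none
Why: Buffered fluoride cleaves the two tertiary trimethylsilyl ethers under conditions too mild to cyclise the prenyl group onto the enol or to ionise the tertiary alcohols.

**Compound list**
1 | cyclopent-2-en-1-one | O=C1CCC=C1 | starting material
2 | nitromethane | C[N+](=O)[O-] | starting material
3 | (3R)-3-(nitromethyl)cyclopentan-1-one | O=C1C[C@@H](CC1)C[N+](=O)[O-] | intermediate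
4 | tert-butyl 2-(bromomethyl)prop-2-enoate | C=C(CBr)C(=O)OC(C)(C)C | starting material
5 | tert-butyl 2-methylidene-4-nitro-4-[(1R)-3-oxocyclopentyl]butanoate (nitro carbon epimers) | C=C(CC([N+](=O)[O-])[C@H]1CC(=O)CC1)C(=O)OC(C)(C)C | intermediate
6 | tert-butyl (3aR,7aR)-4-nitro-1-oxooctahydro-1H-indene-6-carboxylate (C4, C6 epimers) | CC(C)(C)OC(=O)C1C[C@@H]2[C@@H](CCC2=O)C([N+](=O)[O-])C1 | intermediate
7 | potassium nitronate of 6 | CC(C)(C)OC(=O)C1C[C@@H]2[C@@H](CCC2=O)C(=[N+]([O-])[O-])C1.[K+] | intermediate
8 | tert-butyl (3aR,7aR)-1,4-dioxooctahydro-1H-indene-6-carboxylate (C6 epimers) | CC(C)(C)OC(=O)C1C[C@@H]2[C@@H](CCC2=O)C(=O)C1 | intermediate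
9 | tert-butyl (1S,3aR,4S,7aR)-1,4-dihydroxy-1,4-dimethyloctahydro-1H-indene-6-carboxylate (C6 epimers) | CC(C)(C)OC(=O)C1C[C@@H]2[C@@H](CC[C@]2(C)O)[C@@](C)(O)C1 | intermediate
10 | tert-butyl (1S,3aR,4S,7aR)-1,4-dimethyl-1,4-bis[(trimethylsilyl)oxy]octahydro-1H-indene-6-carboxylate (C6 epimers) | CC(C)(C)OC(=O)C1C[C@@H]2[C@@H](CC[C@]2(C)O[Si](C)(C)C)[C@@](C)(O[Si](C)(C)C)C1 | intermediate
11 | 2,2,5-trimethyl-1,3-dioxane-4,6-dione | CC1C(=O)OC(C)(C)OC1=O | starting material
12 | 3-tert-butoxy-2-methyl-3-oxopropanoic acid (racemic) | CC(C(O)=O)C(=O)OC(C)(C)C | intermediate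
13 | 2,2-diphenylethan-1-ol | OCC(c1ccccc1)c1ccccc1 | starting material
14 | 1-tert-butyl 3-(2,2-diphenylethyl) 2-methylpropanedioate (racemic) | CC(C(=O)OCC(c1ccccc1)c1ccccc1)C(=O)OC(C)(C)C | intermediate
15 | 1-bromo-3-methylbut-2-ene (prenyl bromide) | CC(C)=CCBr | starting material
16 | 1-tert-butyl 3-(2,2-diphenylethyl) (2R)-2-methyl-2-(3-methylbut-2-en-1-yl)propanedioate | CC(C)(C)OC(=O)[C@](C)(CC=C(C)C)C(=O)OCC(c1ccccc1)c1ccccc1 | intermediate
17 | (2R)-3-tert-butoxy-2-methyl-2-(3-methylbut-2-en-1-yl)-3-oxopropanoic acid | CC(C)(C)OC(=O)[C@](C)(CC=C(C)C)C(O)=O | intermediate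
18 | tert-butyl (2S)-2-(chlorocarbonyl)-2,5-dimethylhex-4-enoate | CC(C)(C)OC(=O)[C@](C)(CC=C(C)C)C(Cl)=O | intermediate
19 | lithium enolate of 10 | [Li+].CC(C)(C)OC([O-])=C1C[C@@H]2[C@@H](CC[C@]2(C)O[Si](C)(C)C)[C@@](C)(O[Si](C)(C)C)C1 | intermediate
20 | tert-butyl (1S,3aR,4S,6R,7aR)-6-[(2R)-2-(tert-butoxycarbonyl)-2,5-dimethylhex-4-enoyl]-1,4-dimethyl-1,4-bis[(trimethylsilyl)oxy]octahydro-1H-indene-6-carboxylate | CC(C)(C)OC(=O)[C@](C)(CC=C(C)C)C(=O)[C@]1(C[C@@H]2[C@@H](CC[C@]2(C)O[Si](C)(C)C)[C@@](C)(O[Si](C)(C)C)C1)C(=O)OC(C)(C)C | intermediate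
21 | bis(trimethylsilyl) ester corresponding to 20 | C[Si](C)(C)OC(=O)[C@](C)(CC=C(C)C)C(=O)[C@]1(C[C@@H]2[C@@H](CC[C@]2(C)O[Si](C)(C)C)[C@@](C)(O[Si](C)(C)C)C1)C(=O)O[Si](C)(C)C | intermediate
22 | acyl chloride trimethylsilyl ester (drawn with the chloride on the methyl/prenyl side; the other regioisomer closes to the same anhydride) | ClC(=O)[C@](C)(CC=C(C)C)C(=O)[C@]1(C[C@@H]2[C@@H](CC[C@]2(C)O[Si](C)(C)C)[C@@](C)(O[Si](C)(C)C)C1)C(=O)O[Si](C)(C)C | intermediate
23 | (1S,3aR,4S,5'R,6R,7aR)-1,4,5'-trimethyl-5'-(3-methylbut-2-en-1-yl)-1,4-bis[(trimethylsilyl)oxy]octahydrospiro[indene-6,3'-oxane]-2',4',6'-trione (spiro 3-oxoglutaric anhydride) | O1C(=O)[C@](C)(CC=C(C)C)C(=O)[C@]2(C[C@@H]3[C@@H](CC[C@]3(C)O[Si](C)(C)C)[C@@](C)(O[Si](C)(C)C)C2)C1=O | intermediate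
24 | (2R)-2-methylbutanoic acid | CC[C@@H](C)C(O)=O | starting material
25 | (3R)-3-methylpentan-2-one | CC[C@@H](C)C(C)=O | intermediate
26 | lithium (3R)-3-methylpent-1-en-2-olate | [Li+].C=C([O-])[C@H](C)CC | intermediate
27 | dilithium salt of the ring-opened diketone carboxylate (drawn for attack at the carbonyl next to the methyl/prenyl carbon; the regioisomer converges) | [Li+].[Li+].CC[C@@H](C)C(=O)C=C([O-])[C@](C)(CC=C(C)C)C(=O)[C@]1(C[C@@H]2[C@@H](CC[C@]2(C)O[Si](C)(C)C)[C@@](C)(O[Si](C)(C)C)C1)C([O-])=O | intermediate
28 | ring-opened triketo acid | CC[C@@H](C)C(=O)CC(=O)[C@](C)(CC=C(C)C)C(=O)[C@]1(C[C@@H]2[C@@H](CC[C@]2(C)O[Si](C)(C)C)[C@@](C)(O[Si](C)(C)C)C1)C(O)=O | intermediate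
29 | target bis(trimethylsilyl) ether: 4-hydroxy-1',4',5-trimethyl-5-(3-methylbut-2-en-1-yl)-3-[(2R)-2-methylbutanoyl]-1',4'-bis[(trimethylsilyl)oxy]octahydrospiro[cyclohex-3-ene-1,6'-indene]-2,6-dione, configuration as in the SMILES | CC[C@@H](C)C(=O)C1=C(O)[C@](C)(CC=C(C)C)C(=O)[C@]2(C[C@@H]3[C@@H](CC[C@]3(C)O[Si](C)(C)C)[C@@](C)(O[Si](C)(C)C)C2)C1=O | intermediate
30 | CNP0236509.3: 1',4,4'-trihydroxy-1',4',5-trimethyl-5-(3-methylbut-2-en-1-yl)-3-[(2R)-2-methylbutanoyl]octahydrospiro[cyclohex-3-ene-1,6'-indene]-2,6-dione, (1'S,3a'R,4'S,7a'R), spiro centre and C5 as in the SMILES | CC[C@@H](C)C(=O)C1=C(O)[C@](C)(CC=C(C)C)C(=O)[C@]2(C[C@@H]3[C@@H](CC[C@]3(C)O)[C@@](C)(O)C2)C1=O | target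

**Summary**
Total step count: 16. Longest linear sequence: 10 steps (steps 1 to 6, 12, 13, 15, 16).

Steps most likely to fail:

1. Step 15. After the anhydride has opened, ring closure may stall through O-acylation to an enol lactone that does not migrate, rearrangement of the activated acid to an N-acylurea, or loss of CO2 from the beta-keto acid before it is activated. The fallback uses known chemistry, sets out from 23 and 26 and returns at 29. Only the enolate opening is run; the cold mixture is brought to pH 4 and the crude keto acid 28 is esterified at once with (trimethylsilyl)diazomethane in toluene/MeOH at 0 °C to the methyl ester of the triketo acid F1, which cannot decarboxylate and can be purified. F1 is then closed by a Dieckmann-type Claisen condensation (KOtBu, THF, 0 °C to rt): the diketone anion attacks the ester, methoxide leaves, and the stable triketone enolate drives the equilibrium to 29.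

2. Step 12. Bond formation between two fully substituted centres may be slow, so that O-acylation of the ketene acetal oxygen or decomposition of the enolate on warming takes over. The fallback sets out from 18 and 19 and returns at 20. Acyl chloride 18 is reduced at −78 °C with LiAlH(OtBu)3 to the aldehyde tert-butyl (2R)-2-formyl-2,5-dimethylhex-4-enoate F2, which has no alpha-hydrogen. F2 is added to enolate 19 at −78 °C in an aldol addition (an aldehyde is smaller and cannot be O-acylated), with the same equatorial approach to C6, giving the beta-hydroxy ester F3 as a mixture of carbinol epimers. Oxidation of F3 with 1,1,1-triacetoxy-1,1-dihydro-1,2-benziodoxol-3(1H)-one (NaHCO3, CH2Cl2) gives 20.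

3. Step 3. The enamine may form mainly on the unsubstituted side of the ketone while the amine or the nitro compound adds to the acrylate between molecules, so that ring closure is slow and oligomers form. The fallback sets out from 1, 2 and 4 and returns at 6. Nitromethane 2 (large excess) is first allylated with 4 (K2CO3, MeCN) to tert-butyl 2-methylidene-4-nitrobutanoate F4. F4 and 1 are then combined under the primary-amine catalyst of step 1: the iminium-mediated nitro-Michael addition sets C3a and leaves the enamine at C7a, which adds to the tethered acrylate before hydrolysis. This Michael/Michael cascade would give 6 directly and bypass 3 and 5.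

Further compounds
F1 | step 15 | methyl ester of triketo acid 28 | CC[C@@H](C)C(=O)CC(=O)[C@](C)(CC=C(C)C)C(=O)[C@]1(C[C@@H]2[C@@H](CC[C@]2(C)O[Si](C)(C)C)[C@@](C)(O[Si](C)(C)C)C1)C(=O)OC
F2 | step 12 | tert-butyl (2R)-2-formyl-2,5-dimethylhex-4-enoate | CC(C)(C)OC(=O)[C@](C)(CC=C(C)C)C=O
F3 | step 12 | beta-hydroxy ester from aldol addition of 19 to F2 (carbinol epimers) | CC(C)(C)OC(=O)[C@](C)(CC=C(C)C)C(O)[C@]1(C[C@@H]2[C@@H](CC[C@]2(C)O[Si](C)(C)C)[C@@](C)(O[Si](C)(C)C)C1)C(=O)OC(C)(C)C
F4 | step 3 | tert-butyl 2-methylidene-4-nitrobutanoate | C=C(CC[N+](=O)[O-])C(=O)OC(C)(C)C
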